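**Retrosynthetic overview**
- The target, (R)-N-acetyltortuosamine, comes from the (R)-6,6-disubstituted 7,8-dihydroquinolin-5(6H)-one by removal of the C5 carbonyl.
- The C6–aryl bond and the quaternary stereocentre come from an enantioselective Pd-catalysed α-arylation of the racemic 6-(2-amidoethyl) ketone with 3,4-dimethoxyphenyl triflate.
- The key C6–CH2 bond is made with reversed polarity: the 6-bromo ketone acts as an enolonium equivalent (electrophilic α-keto radical) toward the nucleophilic β-carbon of N-methyl-N-vinylacetamide, which delivers the whole side chain at its final oxidation level.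
- No ring is formed: the pyridine ring and the carbocycle are bought fused in 7,8-dihydroquinolin-5(6H)-one.

Assumption: asymmetric induction by difluorphos is expected by analogy with 2-methyl-1-tetralone; the ligand is used as whichever antipode is found to give the (R)-configured quaternary ketone.

**Step 1**
Reactants: 1 7,8-dihydroquinolin-5(6H)-one
Product: 2 rac-6-bromo-7,8-dihydroquinolin-5(6H)-one
Conditions: Br2 (1.0 equiv), 33% HBr/AcOH, rt; hydrobromide salt collected, freed with cold aq NaHCO3/CH2Cl2 and used at once
Reagents that add atoms: bromine, BrBr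
Why: Acid-catalysed enolisation can only occur toward C6 and the enol is brominated once (the protonated pyridine ring is inert to Br2), a standard ketone α-bromination; the new C6 centre is racemic and of no consequence.

**Step 2**
Reactants: 2 rac-6-bromo-7,8-dihydroquinolin-5(6H)-one; 3 N-methyl-N-vinylacetamide
Product: 4 rac-N-methyl-N-[2-(5-oxo-5,6,7,8-tetrahydroquinolin-6-yl)ethyl]acetamide
Conditions: Ir(ppy)3 [tris(2-phenylpyridinato)iridium] (1 mol %), Hantzsch ester (1.3 equiv), 3 (5 equiv), 2,6-lutidine (1.2 equiv), degassed MeCN, blue LEDs (450 nm), rt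
Reagents that add atoms: none
Why: Proposed new method: photoexcited Ir(ppy)3 reduces the C–Br bond of 2 to the electrophilic α-keto radical (an enolonium equivalent), which adds in a polarity-matched step to the electron-rich terminal carbon of enamide 3, and the resulting α-amido radical is quenched by hydrogen-atom transfer from Hantzsch ester (or, after oxidation to the N-acyliminium ion, by hydride transfer from it), so two natively nucleophilic carbons are joined; the closest known reaction types are the visible-light photoredox alkylation of enamides with α-bromo carbonyl compounds and Giese-type reductive radical additions; C6 is formed racemic and is reset in step 4.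

**Step 3**
Reactants: 5 3,4-dimethoxyphenol
Product: 6 3,4-dimethoxyphenyl trifluoromethanesulfonate
Conditions: Tf2O (1.1 equiv), pyridine (2 equiv), CH2Cl2, 0 °C to rt
Reagents that add atoms: trifluoromethanesulfonic anhydride, O=S(=O)(OS(=O)(=O)C(F)(F)F)C(F)(F)F
Why: O-Sulfonylation of the phenol with Tf2O (aryl triflate formation) is fast and clean; no stereocentre is involved.

**Step 4**
Reactants: 4 rac-N-methyl-N-[2-(5-oxo-5,6,7,8-tetrahydroquinolin-6-yl)ethyl]acetamide; 6 3,4-dimethoxyphenyl trifluoromethanesulfonate
Product: 7 N-{2-[(6R)-6-(3,4-dimethoxyphenyl)-5-oxo-5,6,7,8-tetrahydroquinolin-6-yl]ethyl}-N-methylacetamide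
Conditions: Pd(dba)2 (5 mol %), difluorphos (6 mol %, antipode chosen for the C6 configuration of 7), NaOt-Bu (1.5 equiv), 6 (1.1 equiv), toluene, 60 °C
Reagents that add atoms: none
Why: Buchwald–Hartwig-type enantioselective ketone α-arylation: NaOt-Bu forms the C6 enolate of 4 (its most acidic site), oxidative addition of 6 to zerovalent palladium gives a cationic arylpalladium–difluorphos complex, and the enantiodetermining C–C reductive elimination from the diastereomeric palladium enolates in the C2-symmetric ligand pocket creates the quaternary (R)-centre, as precedented for 2-alkyl-1-tetralones with aryl triflates.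

**Step 5**
Reactants: 7 N-{2-[(6R)-6-(3,4-dimethoxyphenyl)-5-oxo-5,6,7,8-tetrahydroquinolin-6-yl]ethyl}-N-methylacetamide
Product: 9 N-{2-[(6R)-6-(3,4-dimethoxyphenyl)-5,6,7,8-tetrahydroquinolin-6-yl]ethyl}-N-methylacetamide, via tosylhydrazone 8 (not isolated)
Conditions: TsNHNH2 (1.5 equiv), TsOH·H2O (cat.), 4 Å MS, CHCl3, 60 °C; then catecholborane (3 equiv), 0 °C to rt; then NaOAc·3H2O, 60 °C
Reagents that add atoms: none
Why: Kabalka-type reductive deoxygenation: the tosylhydrazone is reduced at C=N by catecholborane and acetate then triggers loss of sulfinate and N2 to leave CH2 under conditions that spare the amide, the aryl ethers and the pyridine, and because no cation or long-lived radical is formed next to C6 the quaternary stereocentre is untouched.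

**Compound list**
1 | 7,8-dihydroquinolin-5(6H)-one | O=C1CCCc2ncccc12 | starting material
2 | rac-6-bromo-7,8-dihydroquinolin-5(6H)-one | O=C1C(Br)CCc2ncccc12 | intermediate
3 | N-methyl-N-vinylacetamide | C=CN(C)C(C)=O | starting material
4 | rac-N-methyl-N-[2-(5-oxo-5,6,7,8-tetrahydroquinolin-6-yl)ethyl]acetamide | CC(=O)N(C)CCC1CCc2ncccc2C1=O | intermediate
5 | 3,4-dimethoxyphenol | COc1ccc(O)cc1OC | starting material
6 | 3,4-dimethoxyphenyl trifluoromethanesulfonate | COc1ccc(OS(=O)(=O)C(F)(F)F)cc1OC | intermediate
7 | N-{2-[(6R)-6-(3,4-dimethoxyphenyl)-5-oxo-5,6,7,8-tetrahydroquinolin-6-yl]ethyl}-N-methylacetamide | COc1ccc([C@]2(CCN(C)C(C)=O)CCc3ncccc3C2=O)cc1OC | intermediate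
8 | N-{2-[(6R)-6-(3,4-dimethoxyphenyl)-5-[2-(4-methylbenzenesulfonyl)hydrazinylidene]-5,6,7,8-tetrahydroquinolin-6-yl]ethyl}-N-methylacetamide (tosylhydrazone of 7) | COc1ccc([C@]2(CCN(C)C(C)=O)CCc3ncccc3C2=NNS(=O)(=O)c2ccc(C)cc2)cc1OC | intermediate
9 | N-{2-[(6R)-6-(3,4-dimethoxyphenyl)-5,6,7,8-tetrahydroquinolin-6-yl]ethyl}-N-methylacetamide | COc1ccc([C@]2(CCN(C)C(C)=O)CCc3ncccc3C2)cc1OC | target

**Step count**
Total steps: 5. Longest linear sequence: 4 (steps 1, 2, 4 and 5; step 3 is a one-step side branch).

**Steps most likely to fail**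

Step 2. The α-keto radical may simply be reduced back to 1, the enamide may telomerise or hydrolyse, the N-acyliminium ion may be trapped by the ketone enol, and free 2 alkylates its own pyridine nitrogen on standing. The fallback sets out from 2 and comes back at 4 and replaces the reductive photoredox coupling by a xanthate group-transfer chain. Bromide is displaced with KSC(S)OEt in acetone at 0 °C to give O-ethyl S-(5-oxo-5,6,7,8-tetrahydroquinolin-6-yl) carbonodithioate F1. Dilauroyl peroxide (portions) in refluxing 1,2-dichloroethane with 3 then gives the adduct O-ethyl S-{1-[acetyl(methyl)amino]-2-(5-oxo-5,6,7,8-tetrahydroquinolin-6-yl)ethyl} carbonodithioate F2. Finally (TMS)3SiH and AIBN in toluene at 80 °C remove the xanthate and give 4.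

Step 4. Reductive elimination to the congested quaternary centre may be slow, arylation may divert to the vinylogously activated C8 position, and the enantioselectivity with a side chain larger than methyl is untested. The fallback sets out from 1 and comes back at 7 and reverses the order of the two bond formations. Racemic α-arylation of 1 with 4-bromo-1,2-dimethoxybenzene (Pd(OAc)2, XPhos, NaOt-Bu, toluene, 80 °C) occurs cleanly at the C6 methylene and gives rac-6-(3,4-dimethoxyphenyl)-7,8-dihydroquinolin-5(6H)-one F3. Its doubly activated C6–H is then alkylated under chiral phase-transfer catalysis (a cinchona-derived N-(9-anthracenylmethyl) quaternary ammonium bromide, pseudo-enantiomer chosen for (R), 50% aq KOH, toluene, 0 °C) with N-(2-iodoethyl)-N-methylacetamide F4 to give 7 directly. F4 is made from commercial N-(2-hydroxyethyl)-N-methylacetamide with I2, PPh3 and imidazole.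

Step 5. The ketone is flanked by the quaternary carbon and may resist tosylhydrazone formation or hydride delivery. The fallback sets out from 7 and comes back at 9 and removes the oxygen by a radical route. NaBH4 in MeOH at 0 °C gives N-{2-[(6R)-6-(3,4-dimethoxyphenyl)-5-hydroxy-5,6,7,8-tetrahydroquinolin-6-yl]ethyl}-N-methylacetamide F5 (C5 epimers). 1,1'-Thiocarbonyldiimidazole with DMAP in 1,2-dichloroethane at 80 °C gives O-{(6R)-6-(3,4-dimethoxyphenyl)-6-[2-(N-methylacetamido)ethyl]-5,6,7,8-tetrahydroquinolin-5-yl} 1H-imidazole-1-carbothioate F6. Bu3SnH and AIBN in toluene at 110 °C (Barton–McCombie) then give 9; the pyridyl-stabilised C5 radical has no driving force for aryl migration.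

**Further compounds**
F1 | step 2 | O-ethyl S-(5-oxo-5,6,7,8-tetrahydroquinolin-6-yl) carbonodithioate (racemic) | CCOC(=S)SC1CCc2ncccc2C1=O
F2 | step 2 | O-ethyl S-{1-[acetyl(methyl)amino]-2-(5-oxo-5,6,7,8-tetrahydroquinolin-6-yl)ethyl} carbonodithioate (diastereomer mixture) | CCOC(=S)SC(CC1CCc2ncccc2C1=O)N(C)C(C)=O
F3 | step 4 | rac-6-(3,4-dimethoxyphenyl)-7,8-dihydroquinolin-5(6H)-one | COc1ccc(C2CCc3ncccc3C2=O)cc1OC
F4 | step 4 | N-(2-iodoethyl)-N-methylacetamide | CC(=O)N(C)CCI
F5 | step 5 | N-{2-[(6R)-6-(3,4-dimethoxyphenyl)-5-hydroxy-5,6,7,8-tetrahydroquinolin-6-yl]ethyl}-N-methylacetamide (C5 epimers) | COc1ccc([C@]2(CCN(C)C(C)=O)CCc3ncccc3C2O)cc1OC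
F6 | step 5 | O-{(6R)-6-(3,4-dimethoxyphenyl)-6-[2-(N-methylacetamido)ethyl]-5,6,7,8-tetrahydroquinolin-5-yl} 1H-imidazole-1-carbothioate (C5 epimers) | COc1ccc([C@]2(CCN(C)C(C)=O)CCc3ncccc3C2OC(=S)n2ccnc2)cc1OC
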